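**Retrosynthetic overview**
- Target acid ⇐ methyl ester ⇐ Heck coupling (C2'–C3' bond) of a 2-methyl-2-vinylchroman ester with an (E)-trisubstituted alkenyl iodide.
- 2-Vinylchroman ester ⇐ intramolecular pyridazine–alkyne [4+2] cycloaddition, then loss of N2: the benzene ring and the dihydropyran ring are made together, the arene de novo.
- Cycloaddition precursor ⇐ SNAr of a tertiary alkoxide on methyl 6-chloropyridazine-3-carboxylate; the enynol ⇐ (R)-linalool by ozonolysis and Ohira–Bestmann alkynylation.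
- Alkenyl iodide ⇐ dihydro-β-ionone (ketone → alkyne → Zr-catalysed carboalumination/iodination).
- Ring order: trimethylcyclohexene bought intact; benzene and pyran rings formed simultaneously in step 4. The C2 stereocentre is linalool's carbinol carbon and no bond to it is ever broken.

Assumption: the target stereocentre is (R), and (R)-(−)-linalool of high ee (natural grade, ≥97% ee) is used, so the ee of the target equals that of the linalool.

**Route**

Step 1
Reactants: 1 (R)-(−)-linalool [(3R)-3,7-dimethylocta-1,6-dien-3-ol]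
Product: 3 (5R)-5-ethenyl-5-methyloxolan-2-ol (lactol; anomer mixture), via secondary ozonide 2 (not isolated)
Conditions: O3, CH2Cl2, −78 °C (Sudan Red 7B end point); then PPh3, −78 °C → rt
Reagents that add atoms: ozone, [O-][O+]=O
Why: Ozonolysis; the electron-rich trisubstituted alkene is consumed well before the monosubstituted vinyl group, and the γ-hydroxy aldehyde released on reductive work-up closes to the lactol without touching the carbinol stereocentre.

Step 2
Reactants: 3 (5R)-5-ethenyl-5-methyloxolan-2-ol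
Product: 5 (3R)-3-methylhept-1-en-6-yn-3-ol, via open-chain hydroxy aldehyde 4 (not isolated)
Conditions: Bestmann–Ohira reagent (1.3 equiv), K2CO3, MeOH, 0 °C → rt
Reagents that add atoms: dimethyl (1-diazo-2-oxopropyl)phosphonate (Bestmann–Ohira reagent), CC(=O)C(=[N+]=[N-])P(=O)(OC)OC
Why: Seyferth–Gilbert homologation in the Ohira–Bestmann version; the lactol reacts through its open aldehyde form and gains one carbon as a terminal alkyne under conditions that leave the tertiary allylic alcohol alone.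

Step 3
Reactants: 5 (3R)-3-methylhept-1-en-6-yn-3-ol; 6 methyl 6-chloropyridazine-3-carboxylate
Product: 8 methyl 6-{[(3R)-3-methylhept-1-en-6-yn-3-yl]oxy}pyridazine-3-carboxylate, via potassium alkoxide 7 (not isolated)
Conditions: KHMDS (1.05 equiv), THF, −78 °C; then 6, −78 → 0 °C
Reagents that add atoms: none
Why: SNAr (addition–elimination) at C6 of the chlorodiazine, activated by the ring nitrogens and the para ester, should outrun attack of the hindered alkoxide on the ester; the O–C(stereocentre) bond is not broken, so configuration is retained.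

Step 4
Reactants: 8 methyl 6-{[(3R)-3-methylhept-1-en-6-yn-3-yl]oxy}pyridazine-3-carboxylate
Product: 10 methyl (2R)-2-ethenyl-2-methyl-3,4-dihydro-2H-chromene-6-carboxylate, via diazabicyclooctatriene cycloadduct 9 (not isolated)
Conditions: 1,2-Cl2C6H4 (0.02 M, degassed), BHT (10 mol%), K2CO3 (solid, trace-acid scavenger), 175 °C, sealed tube
Reagents that add atoms: none
Why: Intramolecular inverse-electron-demand Diels–Alder reaction of the ester-activated 1,2-diazine (across C3/C6) with the tethered terminal alkyne, then retro-Diels–Alder loss of N2, forms the benzene and dihydropyran rings in one operation; the tether fixes the ester para to oxygen, the gem-disubstituted carbon next to oxygen favours the folded conformer (Thorpe–Ingold), and the stereocentre is a spectator.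

Step 5
Reactants: 11 dihydro-β-ionone [4-(2,6,6-trimethylcyclohex-1-en-1-yl)butan-2-one]
Product: 14 2-(but-3-yn-1-yl)-1,3,3-trimethylcyclohex-1-ene, via enol phosphate 12 (not isolated), via lithium acetylide 13 (not isolated)
Conditions: LDA (1.05 equiv), THF, −78 °C; ClP(O)(OEt)2, −78 °C → rt; then LDA (2.3 equiv), −78 °C → rt; H2O
Reagents that add atoms: none
Why: Negishi's methyl ketone to terminal alkyne conversion; kinetic enolisation at the methyl group, O-phosphorylation and LDA-induced β-elimination of diethyl phosphate from the enol phosphate.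

Step 6
Reactants: 14 2-(but-3-yn-1-yl)-1,3,3-trimethylcyclohex-1-ene
Product: 16 2-[(3E)-4-iodo-3-methylbut-3-en-1-yl]-1,3,3-trimethylcyclohex-1-ene, via alkenylalane 15 (not isolated)
Conditions: AlMe3 (2 equiv), Cp2ZrCl2 (0.25 equiv), CH2Cl2, 0 °C → rt; then I2, THF, −30 → 0 °C
Reagents that add atoms: trimethylaluminium, C[Al](C)C; iodine, II
Why: Negishi zirconium-catalysed carboalumination adds Me and Al syn with Al at the terminal carbon, and iodinolysis with retention gives the (E)-trisubstituted alkenyl iodide; the tetrasubstituted ring alkene is inert.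

Step 7
Reactants: 10 methyl (2R)-2-ethenyl-2-methyl-3,4-dihydro-2H-chromene-6-carboxylate; 16 2-[(3E)-4-iodo-3-methylbut-3-en-1-yl]-1,3,3-trimethylcyclohex-1-ene
Product: 17 methyl (2R)-2-methyl-2-[(1E,3E)-4-methyl-6-(2,6,6-trimethylcyclohex-1-en-1-yl)hexa-1,3-dien-1-yl]-3,4-dihydro-2H-chromene-6-carboxylate
Conditions: Pd(OAc)2 (5 mol%), Bu4NCl (1 equiv), K2CO3 (2.5 equiv), DMF, 50 °C
Reagents that add atoms: none
Why: Mizoroki–Heck alkenylation under Jeffery conditions; the alkenyl–Pd adds to the unsubstituted vinyl terminus, syn β-hydride elimination (only C2' carries β-hydrogens, C2 is quaternary) gives the (E)-C1'=C2' alkene, and the iodide geometry is retained, so the diene is (1E,3E).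

Step 8
Reactants: 17 methyl (2R)-2-methyl-2-[(1E,3E)-4-methyl-6-(2,6,6-trimethylcyclohex-1-en-1-yl)hexa-1,3-dien-1-yl]-3,4-dihydro-2H-chromene-6-carboxylate
Product: 19 (2R)-2-methyl-2-[(1E,3E)-4-methyl-6-(2,6,6-trimethylcyclohex-1-en-1-yl)hexa-1,3-dien-1-yl]-3,4-dihydro-2H-chromene-6-carboxylic acid (target), via lithium carboxylate 18 (not isolated)
Conditions: LiOH·H2O (5 equiv), THF/MeOH/H2O 3:1:1, 40 °C; then 1 M HCl to pH 4, 0 °C
Reagents that add atoms: lithium hydroxide, [Li+].[OH-]
Why: Ester saponification (BAc2); the diene and the tertiary aryl ether are base-stable, and cold acidification only to pH 4 avoids ionising the dienylic tertiary ether.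

**Compound list**

1 | (R)-(−)-linalool, (3R)-3,7-dimethylocta-1,6-dien-3-ol | C=C[C@](C)(O)CCC=C(C)C | starting material
2 | (3R)-5-(5,5-dimethyl-1,2,4-trioxolan-3-yl)-3-methylpent-1-en-3-ol (secondary ozonide, epimers at the trioxolane carbon) | C=C[C@](C)(O)CCC1OOC(C)(C)O1 | intermediate
3 | (5R)-5-ethenyl-5-methyloxolan-2-ol (anomer mixture) | C=C[C@@]1(C)CCC(O)O1 | intermediate
4 | (4R)-4-hydroxy-4-methylhex-5-enal | C=C[C@](C)(O)CCC=O | intermediate
5 | (3R)-3-methylhept-1-en-6-yn-3-ol | C=C[C@](C)(O)CCC#C | intermediate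
6 | methyl 6-chloropyridazine-3-carboxylate | COC(=O)c1ccc(Cl)nn1 | starting material
7 | potassium (3R)-3-methylhept-1-en-6-yn-3-olate | C=C[C@](C)([O-])CCC#C.[K+] | intermediate
8 | methyl 6-{[(3R)-3-methylhept-1-en-6-yn-3-yl]oxy}pyridazine-3-carboxylate | COC(=O)c1ccc(O[C@@](C)(C=C)CCC#C)nn1 | intermediate
9 | [4+2] cycloadduct: 2,3-diazabicyclo[2.2.2]octa-2,5,7-triene with CO2Me on one bridgehead and the O–C(Me)(vinyl)–CH2CH2 tether joining the other bridgehead to C7 (both bridgehead diastereomers converge on 10) | COC(=O)C12C=CC3(N=N1)O[C@@](C)(C=C)CCC3=C2 | intermediate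
10 | methyl (2R)-2-ethenyl-2-methyl-3,4-dihydro-2H-chromene-6-carboxylate | C=C[C@@]1(C)CCc2cc(C(=O)OC)ccc2O1 | intermediate
11 | dihydro-β-ionone, 4-(2,6,6-trimethylcyclohex-1-en-1-yl)butan-2-one | CC(=O)CCC1=C(C)CCCC1(C)C | starting material
12 | diethyl 4-(2,6,6-trimethylcyclohex-1-en-1-yl)but-1-en-2-yl phosphate | C=C(CCC1=C(C)CCCC1(C)C)OP(=O)(OCC)OCC | intermediate
13 | lithium 4-(2,6,6-trimethylcyclohex-1-en-1-yl)but-1-yn-1-ide | [Li]C#CCCC1=C(C)CCCC1(C)C | intermediate
14 | 2-(but-3-yn-1-yl)-1,3,3-trimethylcyclohex-1-ene | C#CCCC1=C(C)CCCC1(C)C | intermediate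
15 | dimethyl[(1E)-2-methyl-4-(2,6,6-trimethylcyclohex-1-en-1-yl)but-1-en-1-yl]alumane | C[Al](C)/C=C(\C)CCC1=C(C)CCCC1(C)C | intermediate
16 | 2-[(3E)-4-iodo-3-methylbut-3-en-1-yl]-1,3,3-trimethylcyclohex-1-ene | I/C=C(\C)CCC1=C(C)CCCC1(C)C | intermediate
17 | methyl (2R)-2-methyl-2-[(1E,3E)-4-methyl-6-(2,6,6-trimethylcyclohex-1-en-1-yl)hexa-1,3-dien-1-yl]-3,4-dihydro-2H-chromene-6-carboxylate | CC1=C(CC/C(C)=C/C=C/[C@@]2(C)CCc3cc(C(=O)OC)ccc3O2)C(C)(C)CCC1 | intermediate
18 | lithium (2R)-2-methyl-2-[(1E,3E)-4-methyl-6-(2,6,6-trimethylcyclohex-1-en-1-yl)hexa-1,3-dien-1-yl]-3,4-dihydro-2H-chromene-6-carboxylate | CC1=C(CC/C(C)=C/C=C/[C@@]2(C)CCc3cc(C(=O)[O-])ccc3O2)C(C)(C)CCC1.[Li+] | intermediate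
19 | (2R)-2-methyl-2-[(1E,3E)-4-methyl-6-(2,6,6-trimethylcyclohex-1-en-1-yl)hexa-1,3-dien-1-yl]-3,4-dihydro-2H-chromene-6-carboxylic acid | CC1=C(CC/C(C)=C/C=C/[C@@]2(C)CCc3cc(C(=O)O)ccc3O2)C(C)(C)CCC1 | target

**Totals**
Total step count: 8. Longest linear sequence: 6 steps (1 → 3 → 5 → 8 → 10 → 17 → 19, i.e. steps 1, 2, 3, 4, 7, 8); steps 5 and 6 make the coupling partner 16 in parallel.

**Three steps most likely to fail, with fallbacks**

Step 4 (cycloaddition). Compound 8 is a tertiary allylic heteroaryl ether, so at about 175 °C a [3,3] O→N allyl shift to an N-allyl pyridazinone or elimination of the tertiary ether may outrun the cycloaddition. The fallback sets out from 8 and comes back at 10, replacing the alkyne dienophile by an enamine, which reacts with electron-poor 1,2-diazines at much lower temperature.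
- Anti-Markovnikov hydration of the terminal alkyne of 8 (CpRu(MeCN)3PF6, 5,5'-bis(trifluoromethyl)-2,2'-bipyridine, NMP/H2O, rt) gives the aldehyde methyl 6-{[(3R)-3-methyl-7-oxohept-1-en-3-yl]oxy}pyridazine-3-carboxylate F1.
- Pyrrolidine and 4 Å sieves in toluene (rt → 60–110 °C) convert F1 in the flask into the enamine methyl 6-{[(3R,6E)-3-methyl-7-(pyrrolidin-1-yl)hepta-1,6-dien-3-yl]oxy}pyridazine-3-carboxylate F2.
- F2 undergoes the same intramolecular [4+2] and N2 loss to give methyl (2R)-2-ethenyl-2-methyl-5-(pyrrolidin-1-yl)-3,4,4a,5-tetrahydro-2H-chromene-6-carboxylate F3, which eliminates pyrrolidine (a little AcOH at the end) to give 10.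

Step 3 (SNAr). The hindered tertiary alkoxide may attack the methyl ester instead, and the methoxide released would then consume 6. The fallback sets out from 5 and comes back at 19, carrying a nitrile in place of the ester; the nitrile cannot be transesterified and activates both the SNAr and the cycloaddition more strongly.
- Alkoxide 7 (from 5, KHMDS) and commercial 6-chloropyridazine-3-carbonitrile give 6-{[(3R)-3-methylhept-1-en-6-yn-3-yl]oxy}pyridazine-3-carbonitrile F4.
- Heating as in step 4 gives, through the cycloadduct 2,3-diazabicyclo[2.2.2]octatriene carbonitrile F5, (2R)-2-ethenyl-2-methyl-3,4-dihydro-2H-chromene-6-carbonitrile F6.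
- Heck coupling with 16 as in step 7 gives (2R)-2-methyl-2-[(1E,3E)-4-methyl-6-(2,6,6-trimethylcyclohex-1-en-1-yl)hexa-1,3-dien-1-yl]-3,4-dihydro-2H-chromene-6-carbonitrile F7.
- Hydrolysis (KOH, EtOH/H2O, 100 °C) gives potassium (2R)-2-methyl-2-[(1E,3E)-4-methyl-6-(2,6,6-trimethylcyclohex-1-en-1-yl)hexa-1,3-dien-1-yl]-3,4-dihydro-2H-chromene-6-carboxylate F8, which is acidified to pH 4 to give 19.

Step 7 (Heck). β-Aryloxide elimination from the alkyl–Pd intermediate, or Pd(0) ionisation of the allylic aryl ether, would open the chroman. The fallback sets out from 10 and comes back at 17, reversing the polarity of the coupling.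
- Ozonolysis of the vinyl group of 10 (O3, CH2Cl2, −78 °C; PPh3) gives, through the ozonide methyl (2R)-2-methyl-2-(1,2,4-trioxolan-3-yl)-3,4-dihydro-2H-chromene-6-carboxylate F9, the aldehyde methyl (2R)-2-formyl-2-methyl-3,4-dihydro-2H-chromene-6-carboxylate F10.
- Takai olefination (CrCl2, CHI3, THF, 0 °C) gives methyl (2R)-2-[(E)-2-iodoethenyl]-2-methyl-3,4-dihydro-2H-chromene-6-carboxylate F11.
- Negishi coupling of F11 with alkenylalane 15 (made from 14 as in step 6 without the iodine quench; Pd(PPh3)4 5 mol%, ZnCl2, THF, rt) gives 17.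

**Further compounds**

F1 | step 4 | methyl 6-{[(3R)-3-methyl-7-oxohept-1-en-3-yl]oxy}pyridazine-3-carboxylate | COC(=O)c1ccc(O[C@@](C)(C=C)CCCC=O)nn1
F2 | step 4 | methyl 6-{[(3R,6E)-3-methyl-7-(pyrrolidin-1-yl)hepta-1,6-dien-3-yl]oxy}pyridazine-3-carboxylate | COC(=O)c1ccc(O[C@@](C)(C=C)CC/C=C/N2CCCC2)nn1
F3 | step 4 | methyl (2R)-2-ethenyl-2-methyl-5-(pyrrolidin-1-yl)-3,4,4a,5-tetrahydro-2H-chromene-6-carboxylate | C=C[C@@]1(C)CCC2C(N3CCCC3)C(C(=O)OC)=CC=C2O1
F4 | step 3 | 6-{[(3R)-3-methylhept-1-en-6-yn-3-yl]oxy}pyridazine-3-carbonitrile | N#Cc1ccc(O[C@@](C)(C=C)CCC#C)nn1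
F5 | step 3 | [4+2] cycloadduct of F4 (2,3-diazabicyclo[2.2.2]octatriene carbonitrile) | N#CC12C=CC3(N=N1)O[C@@](C)(C=C)CCC3=C2
F6 | step 3 | (2R)-2-ethenyl-2-methyl-3,4-dihydro-2H-chromene-6-carbonitrile | C=C[C@@]1(C)CCc2cc(C#N)ccc2O1
F7 | step 3 | (2R)-2-methyl-2-[(1E,3E)-4-methyl-6-(2,6,6-trimethylcyclohex-1-en-1-yl)hexa-1,3-dien-1-yl]-3,4-dihydro-2H-chromene-6-carbonitrile | CC1=C(CC/C(C)=C/C=C/[C@@]2(C)CCc3cc(C#N)ccc3O2)C(C)(C)CCC1
F8 | step 3 | potassium (2R)-2-methyl-2-[(1E,3E)-4-methyl-6-(2,6,6-trimethylcyclohex-1-en-1-yl)hexa-1,3-dien-1-yl]-3,4-dihydro-2H-chromene-6-carboxylate | CC1=C(CC/C(C)=C/C=C/[C@@]2(C)CCc3cc(C(=O)[O-])ccc3O2)C(C)(C)CCC1.[K+]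
F9 | step 7 | methyl (2R)-2-methyl-2-(1,2,4-trioxolan-3-yl)-3,4-dihydro-2H-chromene-6-carboxylate | O1COC(O1)[C@@]2(C)CCc3cc(C(=O)OC)ccc3O2
F10 | step 7 | methyl (2R)-2-formyl-2-methyl-3,4-dihydro-2H-chromene-6-carboxylate | O=C[C@@]1(C)CCc2cc(C(=O)OC)ccc2O1
F11 | step 7 | methyl (2R)-2-[(E)-2-iodoethenyl]-2-methyl-3,4-dihydro-2H-chromene-6-carboxylate | I/C=C/[C@@]1(C)CCc2cc(C(=O)OC)ccc2O1
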